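**Plan**

- Labels: chromanone atoms O1, C2, C3, C4 form ring C, fused to ring A; ring B is the 4-hydroxyphenyl on C2; ring D is the 4-hydroxyphenyl ring bonded to C3 that also carries the enone; ring E is the 2,4-dihydroxyphenyl ketone of the open chalcone.
- Retrosynthesis: the C3–ring D bond (to the carbon ortho to the ring D hydroxyl) and the O1–C2 bond are cut in one operation, leaving two molecules of one chalcone, isoliquiritigenin; cutting its Cα=Cβ bond gives 2,4-dihydroxyacetophenone and 4-hydroxybenzaldehyde.
- Enabling feature: C3 is the enone α-carbon of one chalcone unit and its partner is the ring D carbon ortho to the 4-hydroxyl of the other. These are the two carbon sites that carry spin in the phenoxyl radical of a 4-hydroxystyryl ketone. O1 is the 2'-oxygen of the first unit, placed to close a six-membered ring onto the quinone methide carbon C2 that the coupling leaves behind.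
- Forward: a Claisen–Schmidt condensation joins the chain; one oxidative dimerisation then forms C3–ring D and closes ring C through O1–C2. Rings A, B, D and E come in with the chalcone, and no protecting groups are used.
- Stereochemistry: the enone is E by thermodynamic control; C2 is set in the ring closure by a chiral phosphoric acid, and C3, α to the ketone, equilibrates to the trans (2R,3S) arrangement. Both centres arise in the last step.

Key step: step 2

Assumption: the sense of induction of the phosphoric acid in this closure cannot be deduced with confidence, so whichever enantiomer of TRIP favours the (2R,3S) series is meant.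

**Step 1**
Reactants: 1 2,4-dihydroxyacetophenone; 2 4-hydroxybenzaldehyde
Product: 4 isoliquiritigenin [(E)-1-(2,4-dihydroxyphenyl)-3-(4-hydroxyphenyl)prop-2-en-1-one], via aldol adduct 3 (not isolated)
Conditions: KOH (60% aq, excess), EtOH, rt, N2, dark; then 2 M HCl to pH 4 at 0 °C
Reagents that add atoms: none
Why: Claisen–Schmidt condensation (crossed aldol addition to 3, then E1cB loss of water), in which the methyl ketone of 1 is the only enolisable partner, aldehyde 2 cannot self-condense, the conjugated E-enone is the thermodynamic product and the chalcone stays open as its phenoxide in strong base.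

**Step 2**
Reactants: 4 isoliquiritigenin (two molecules)
Product: 7 target dimer (E)-1-(2,4-dihydroxyphenyl)-3-{4-hydroxy-3-[(2R,3S)-7-hydroxy-2-(4-hydroxyphenyl)-4-oxochroman-3-yl]phenyl}prop-2-en-1-one, via dienone quinone methide adduct 5 (not isolated), via quinone methide phenol 6 (not isolated)
Conditions: Ag2O (0.55 equiv), TRIP [3,3'-bis(2,4,6-triisopropylphenyl)-1,1'-binaphthyl-2,2'-diyl hydrogen phosphate] (10 mol %; enantiomer chosen for (2R,3S)-7), 4 Å MS, EtOAc/CH2Cl2 1:1, 0 °C to rt, N2, dark; Celite filtration, SiO2 chromatography, one recrystallisation (EtOAc/heptane)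
Reagents that add atoms: none
Why: Proposed new method: Ag2O takes one hydrogen atom from the 4-hydroxyl of each of two molecules of 4; the phenoxyl radicals hold spin on the enone α-carbon and on the ring carbon ortho to oxygen, their α/ortho combination gives 5, and tautomerisation of its dienone ring back to the ring D phenol leaves the para-quinone methide 6. The closest known reactions are the Ag2O dehydrodimerisations of 4-hydroxycinnamates and 4-hydroxystilbenes, which join the same two positions but end in a dihydrobenzofuran, and the chiral phosphoric acid-catalysed 1,6-additions of heteroatom and carbon nucleophiles to para-quinone methides; their merger in one flask, with a phenol ortho to a ketone as the nucleophile, has not been shown. Ring C closes by 6-exo-trig oxa-1,6-addition of the 2'-hydroxyl (O1) to the exocyclic quinone methide carbon (C2), which restores ring B as a phenol. C2 is set by the phosphate, which is expected to bridge the quinone methide oxygen and the attacking hydroxyl and so leave one face of C2 open, while C3, flanked by the ketone, ring D and the quinone methide, epimerises by enolisation in 6 and in the product and should end trans to the aryl group on C2 with both aryl groups equatorial. The step needs the α/ortho radical combination in preference to the α/α and carbon/oxygen modes, which the spin pattern of an ortho-unsubstituted 4-hydroxystyryl ketone and the near-stoichiometric charge of oxidant favour, and it needs closure through O1 instead of the ring D oxygen, for which the unstrained chromanone is the expected thermodynamic product whereas the strained five-ring 4-hydroxybenzyl aryl ether can be re-ionised by the acid and returned to 6. The hydroxyls para to the two carbonyl groups are too electron-poor to be oxidised, the planar chalcone of the second unit should not cyclise under a weak acid at or below rt, and acid neutralised by Ag2O is set free again as the silver is reduced to the metal.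

**Compound list**

1 | 2,4-dihydroxyacetophenone, 1-(2,4-dihydroxyphenyl)ethanone | CC(=O)c1ccc(O)cc1O | starting material
2 | 4-hydroxybenzaldehyde | O=Cc1ccc(O)cc1 | starting material
3 | aldol adduct, racemic 1-(2,4-dihydroxyphenyl)-3-hydroxy-3-(4-hydroxyphenyl)propan-1-one | O=C(CC(O)c1ccc(O)cc1)c1ccc(O)cc1O | intermediate
4 | isoliquiritigenin, (E)-1-(2,4-dihydroxyphenyl)-3-(4-hydroxyphenyl)prop-2-en-1-one | O=C(/C=C/c1ccc(O)cc1)c1ccc(O)cc1O | intermediate
5 | dienone quinone methide adduct, 1-(2,4-dihydroxyphenyl)-2-{3-[(E)-3-(2,4-dihydroxyphenyl)-3-oxoprop-1-enyl]-6-oxocyclohexa-2,4-dien-1-yl}-3-(4-oxocyclohexa-2,5-dien-1-ylidene)propan-1-one, mixture of stereoisomers at the two sp3 carbons | O=C1C=CC(=CC(C2C=C(/C=C/C(=O)c3ccc(O)cc3O)C=CC2=O)C(=O)c2ccc(O)cc2O)C=C1 | intermediate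
6 | quinone methide phenol, 1-(2,4-dihydroxyphenyl)-2-{5-[(E)-3-(2,4-dihydroxyphenyl)-3-oxoprop-1-enyl]-2-hydroxyphenyl}-3-(4-oxocyclohexa-2,5-dien-1-ylidene)propan-1-one, epimerising at the future C3 | O=C1C=CC(=CC(c2cc(/C=C/C(=O)c3ccc(O)cc3O)ccc2O)C(=O)c2ccc(O)cc2O)C=C1 | intermediate
7 | (E)-1-(2,4-dihydroxyphenyl)-3-{4-hydroxy-3-[(2R,3S)-7-hydroxy-2-(4-hydroxyphenyl)-4-oxochroman-3-yl]phenyl}prop-2-en-1-one, trans at C2/C3 | O=C(/C=C/c1ccc(O)c([C@@H]2C(=O)c3ccc(O)cc3O[C@H]2c2ccc(O)cc2)c1)c1ccc(O)cc1O | target

**Totals**

Total step count: 2. Longest linear sequence: 2 steps (1 and 2 to 4 to 7).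

**Steps most likely to fail**

The route has only two steps, so step 2 is entered twice, once for each of its two independent failure processes.

1. Step 2, ring closure through the wrong oxygen. The 5-exo attack of the ring D hydroxyl on the quinone methide may outrun the 6-exo attack of O1, and the acid may fail to return the five-ring ether to 6. The dimer would then be isolated mainly in the dihydrobenzofuran series.
 Fallback (known reactions only), setting out from 4 and returning at 7: compound 4 would be dimerised with Ag2O alone in acetone/benzene at rt, the established dehydrodimerisation of 4-hydroxyphenylpropenoids, to give the racemic trans-dihydrobenzofuran dimer F1. Aqueous NaOH in dioxane at rt is known to open 3-acyl-2-aryl-2,3-dihydrobenzofurans by β-elimination of the ring phenoxide. Followed by acidification with HCl to pH 4, it would give the α-aryl-2'-hydroxychalcone F2. Piperidine in EtOH at reflux, the conditions under which α-aryl-2'-hydroxychalcones close by 6-endo-trig oxa-Michael addition, would give the racemic trans-flavanone dimer F3. Return to the five-ring ether from the enone would be a 5-endo-trig closure and is not expected, and the planar ring E chalcone is expected to close more slowly than the twisted α-aryl enone. Separation of F3 on a chiral stationary phase, as in the next fallback, rejoins the route at 7.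

2. Step 2, poor face discrimination at C2. The phosphate may not differentiate the two faces of the quinone methide well enough, or enantiopurity may be lost afterwards by reversible opening of the C2–O1 bond through the 4-hydroxyphenyl group. In either case 7 would arrive with an enantiomeric purity that one recrystallisation cannot lift.
 Fallback (known technique), setting out from enantiomerically impure 7 and returning at 7: stereocontrol is taken from separation instead of catalysis. The two enantiomers of 7 are parted by preparative HPLC on amylose tris(3,5-dimethylphenylcarbamate) coated silica with heptane/EtOH containing 0.1% HCO2H, a standard operation for flavanones, and the acidic eluent keeps the C2–O1 bond closed. No compound outside the list is made (F0).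

3. Step 1, stalled condensation. In strong base both partners are present as electron-rich phenoxides, so enolate formation from 1 and addition to 2 are slow, and forcing the reaction invites degradation of the aldehyde and of the product.
 Fallback, setting out from 1 and 2 and returning at 4: MOMCl and K2CO3 in acetone would convert 1, whose chelated 2-hydroxyl stays free, into 2-hydroxy-4-(methoxymethoxy)acetophenone F4 and, in a separate flask, 2 into 4-(methoxymethoxy)benzaldehyde F5. Condensation of F4 and F5 with KOH in EtOH at rt would give the bis-MOM chalcone F6, (E)-1-[2-hydroxy-4-(methoxymethoxy)phenyl]-3-[4-(methoxymethoxy)phenyl]prop-2-en-1-one. HCl (3 M) in MeOH at 50 °C would then remove both acetals and deliver 4.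

**Further compounds**

F1 | step 2 | racemic trans-(2R*,3R*)-(E)-3-[3-(2,4-dihydroxybenzoyl)-2-(4-hydroxyphenyl)-2,3-dihydro-1-benzofuran-5-yl]-1-(2,4-dihydroxyphenyl)prop-2-en-1-one, both enantiomers drawn | O=C(/C=C/c1ccc2O[C@@H](c3ccc(O)cc3)[C@H](C(=O)c3ccc(O)cc3O)c2c1)c1ccc(O)cc1O.O=C(/C=C/c1ccc2O[C@H](c3ccc(O)cc3)[C@@H](C(=O)c3ccc(O)cc3O)c2c1)c1ccc(O)cc1O
F2 | step 2 | (E)-1-(2,4-dihydroxyphenyl)-2-{5-[(E)-3-(2,4-dihydroxyphenyl)-3-oxoprop-1-enyl]-2-hydroxyphenyl}-3-(4-hydroxyphenyl)prop-2-en-1-one, the new double bond drawn as its E isomer | O=C(/C=C/c1ccc(O)c(c1)/C(=C\c1ccc(O)cc1)C(=O)c1ccc(O)cc1O)c1ccc(O)cc1O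
F3 | step 2 | racemic trans-flavanone dimer, equimolar 7 and its (2S,3R) enantiomer, both drawn | O=C(/C=C/c1ccc(O)c([C@@H]2C(=O)c3ccc(O)cc3O[C@H]2c2ccc(O)cc2)c1)c1ccc(O)cc1O.O=C(/C=C/c1ccc(O)c([C@H]2C(=O)c3ccc(O)cc3O[C@@H]2c2ccc(O)cc2)c1)c1ccc(O)cc1O
F0 | step 2 | none | none
F4 | step 1 | 2-hydroxy-4-(methoxymethoxy)acetophenone | CC(=O)c1ccc(OCOC)cc1O
F5 | step 1 | 4-(methoxymethoxy)benzaldehyde | O=Cc1ccc(OCOC)cc1
F6 | step 1 | (E)-1-[2-hydroxy-4-(methoxymethoxy)phenyl]-3-[4-(methoxymethoxy)phenyl]prop-2-en-1-one | O=C(/C=C/c1ccc(OCOC)cc1)c1ccc(OCOC)cc1O
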